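The flask asked about is the summer run read twice as late: it has the same charge and the same held gas phase, with a last reading at 12.0 h against an asked time of 25 h.

all flasks: substrate 0.50 M; gas phase 31 mM (held)
- summer: the very flask that is asked about, followed so far
- flask: time 25 h

summer run (percent of the substrate charged)

| time / h | target / % | substrate / % |
|---|---|---|
| 0.667 | 8.9 | 93.0 |
| 2.00 | 24.2 | 74.5 |
| 4.00 | 44.1 | 54.2 |
| 5.00 | 54.1 | 45.7 |
| 8.00 | 72.4 | 24.7 |
| 10.0 | 81.8 | 16.5 |
| 12.0 | 86.3 | 11.5 |

(readings scatter by 1 percentage point)

- at the start none of the gas phase is in solution

* the target standing at 25 h, as a percentage of the substrate charged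
* the change that raises the amount of target at 25 h, in percent of the substrate charged most ("none" if none brings more than 2 percentage points) (Friday's / Tuesday's / none)
* amount of target at 25 h, in percent of the substrate charged, after Tuesday's

- Friday's: doubling the saturation concentration of gas phase, all else as stated
- Tuesday's: doubling the transfer coefficient of the gas phase, all else as stated

The reckoning here goes in powers of ten. Read as a pseudo-first-order decay, [substrate] falls from 45.7% at 5.00 h to 11.5% at 12.0 h, which is 0.599 of a power of ten. The summer run therefore gives a reading of 11.7 h for the decade time, the hours in which [substrate] falls by one power of ten.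

The summer run's last reading, at 12.0 h, shows 11.5% of substrate. The flask's [substrate] ends lower because the 13.0 h it runs on are longer than a decade time, which makes 1.11 decade times further. My own reckoning thus leaves 0.887% of substrate. The last reading's balance is short by 2.2 percentage points, and holding that gap gives 96.9% of target. Friday's and Tuesday's speed a decay with 0.887% of substrate to go, less than the margin of 2 points, so my pick is none, and Tuesday's stays within that amount of 96.9%.

The forecast gives 95.5% (92% to 98%), lower than my 96.9%, names none, and puts Tuesday's at 96% (92% to 98.5%): “Either change only speeds up a reaction that is essentially finished”.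

The flask gives 96.6% of target, with none as the best change; Friday's adds 0.14 points, Tuesday's adds 0.048 points, and target after Tuesday's stands at 96.6%.

    gas phase ⇌ dissolved gas, rate k1*(csat - [dissolved gas]) (kL = 0.00170 s⁻¹)
    substrate + dissolved gas → target (k = 0.00210 M⁻¹ s⁻¹)
    target → over-reaction product (k = 4.20 × 10⁻⁷ s⁻¹)

At 25.0 h the flask holds 0.548% of substrate, against the 0.887% reckoned from the decade time. The same flask read at 6.0 h lies 0.0855 of a decade time after the summer reading at 5.00 h, which reckons to 37.5% of substrate, and that neighbouring flask stands at 37.2%.

The runs come from a simulation with made-up constants; noise was put on by code.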